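The data were computed from invented constants; scatter was added.

In this stirred vessel D and J give Q and G, and you want the larch flask's contents at 3.0 d.

| setting | larch | maple | flask |
|---|---|---|---|
| D | 1 M (in portions, 3) | 1 M (in portions, 3) | 1.0 M (in portions, 3) |
| J | 1.1 M | 0.55 M | 1.10 M |
| E | 0.50 M | 0.50 M | 0.500 M |
| remark | the very flask that is asked about, followed so far; portions every 25 min | run made earlier; portions every 25 min | the portions of D follow each other after 25 min, the first at the start |
| time |  |  | 3.0 d |

larch run (percent of the D charged)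

| time / h | D / % | Q / % | G / % |
|---|---|---|---|
| 1.33 | 70.9 | 25.9 | 4.3 |
| 2.50 | 55.0 | 33.5 | 11.5 |
| 4.00 | 46.2 | 33.9 | 19.3 |
| 5.00 | 43.3 | 33.4 | 23.7 |
| 6.00 | 40.7 | 32.1 | 27.0 |
| 8.00 | 38.0 | 30.9 | 30.6 |

maple run (percent of the D charged)

| time / d | D / % | Q / % | G / % |
|---|---|---|---|
| 0.250 | 64.8 | 19.3 | 16.5 |
| 0.333 | 63.2 | 18.9 | 18.1 |
| 0.500 | 61.3 | 17.9 | 20.3 |
| 0.833 | 61.4 | 17.8 | 21.2 |
| 1.25 | 60.5 | 18.5 | 21.5 |
| 2.08 | 60.4 | 17.9 | 21.4 |
| 3.00 | 60.3 | 18.2 | 20.9 |

(each reading ± 0.3 percentage points)



1. how much of the D has reacted by 3.0 d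
2. how much Q there is at 3.0 d, in percent of the D charged
3. how much G there is at 3.0 d, in percent of the D charged

Why did maple stop? From 1.25 d to 3.00 d its D moves from 60.5 % to 60.3 %, inside the scatter. D lost roughly equals Q plus G. I assume one J per D lost, so by that count maple still held [J] = 0.153 M at its stop. I therefore read that stop as a two-way step at balance, not an empty tank. Maple's last reading gives 4.24 /M for the stall quotient, ([Q] + [G])/([D][J]) at the stop, an apparent equilibrium constant.

Where does larch stop? Holding that quotient at larch's charges, I get 0.654 M of D lost, which is 65.4 %. Taking over the G-to-Q ratio of 1.15, as read at maple's last reading, I split this for larch into Q 30.4 % and G 35.0 %.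

Will larch get there in time? Its D stands 12 percentage points above that stop at 4.00 h and 3.4 points above it at 8.00 h. That is a half-time, as read, of 2.26 h, far shorter than the time asked, so I expect larch to be at its stop.

The forecast differs from my reckoning: 74 % of D reacted, Q 26 %, G 47 %, on the ground “That looks like J running out, not equilibrium”.

Larch gives 65.2 % reacted, Q 29.8 %, G 35.5 %, and ten times as long leaves it at 65.2 %.

    Q ⇌ G (K = 1.19, k = 7.41 × 10⁻⁵ /s)
    D + J ⇌ Q (K = 2.05 /M, k = 1.42 × 10⁻⁴ /M/s)
    E + J ⇌ L (K = 0.150 /M, k = 5.12 × 10⁻⁴ /M/s)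

With J by the same subtraction, which counts the 0.0295 M of L as free J, larch's end gives a quotient of 4.19 /M. The forecast's numbers, put through that same subtraction, give 7.80 /M, twice the quotient read from maple.

For the neighbour with 2.8 M of J, the stall quotient gives 89.0 % of D reacted. The computed neighbour gives 89.0 %.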